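The cyclohexane ring of the target has the C1 carboxyl and O5 cis and 1,3-related, and O4 trans to O5. The route therefore rests on disconnecting the O5–acyl lactone bond and the C4 heteroatom back to a cyclohex-3-ene acid: one bromolactonization forms O–C5 and C4–Br, closes the bridged γ-lactone (6-oxabicyclo[3.2.1]octan-7-one) and sets C5 and C4 from C1. Its precursor, (S)-1-hydroxycyclohex-3-ene-1-carboxylic acid, is chiral at C1 and is made enantiopure by a lactate-auxiliary Diels–Alder reaction. The lactone then masks CO2H and O5 while elimination, dihydroxylation anti to the lactone bridge and two ordered acylations complete O3 and O4.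

Key step: step 5

Remark on the chemistry: 1-hydroxycyclohex-3-ene-1-carboxylic acid is not achiral. C1 carries one allylic and one homoallylic ring CH2, so it is a stereocentre and the two alkene carbons are constitutionally different; a chiral brominating catalyst could at best resolve the racemate. The acid is therefore built as the single (S)-enantiomer, and the bromolactonization runs under substrate control with an achiral bromine source.

Numbering: ring atoms are numbered as in quinic acid throughout: C1 (OH, CO2H), C3 (caffeate), C4 (p-coumarate), C5 (free OH). In acid 8 the alkene is C4=C5 in this numbering. The target belongs to the natural (−)-quinic acid series.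

Step 1
Reactants: 1 (R)-lactic acid; 2 pivalaldehyde
Product: 3 (2R,5R)-2-tert-butyl-5-methyl-1,3-dioxolan-4-one (cis)
Conditions: p-toluenesulfonic acid monohydrate (cat.), H2SO4 (cat.), pentane, reflux, Dean–Stark trap; crystallization from Et2O/pentane at −78 °C
Reagents that add atoms: none
Why: Acid-catalysed acetalization with azeotropic removal of water leaves the lactate centre untouched and places the tert-butyl group cis to the methyl group, the cis isomer being enriched by low-temperature crystallization so that a single acetal configuration (R) is carried on.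

Step 2
Reactants: 3 (2R,5R)-2-tert-butyl-5-methyl-1,3-dioxolan-4-one
Product: 5 (R)-2-tert-butyl-5-methylidene-1,3-dioxolan-4-one, via 5-bromo-5-methyl dioxolanone 4 (not isolated)
Conditions: NBS, 2,2'-azobis(2-methylpropionitrile) (cat.), PhCF3, 80 °C; filtration; then Et3N, 0 °C to rt
Reagents that add atoms: none
Why: Radical bromination under Wohl–Ziegler conditions is selective for the captodative C5–H, and E2 loss of HBr can only give the exocyclic alkene, which leaves the acetal carbon as the sole stereocentre of the dienophile.

Step 3
Reactants: 5 (R)-2-tert-butyl-5-methylidene-1,3-dioxolan-4-one; 6 buta-1,3-diene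
Product: 7 (2R,5S)-2-tert-butyl-1,3-dioxaspiro[4.5]dec-7-en-4-one
Conditions: buta-1,3-diene (excess), 2,6-di-tert-butyl-4-methylphenol (inhibitor), toluene, sealed tube, 100 °C
Reagents that add atoms: none
Why: Thermal Diels–Alder reaction of a 2-alkoxyacrylate-type dienophile, in which butadiene adds to the alkene face anti to the tert-butyl group and so sets the spiro carbon (future C1) as S, the minor syn adduct being a diastereomer that chromatography removes.

Step 4
Reactants: 7 (2R,5S)-2-tert-butyl-1,3-dioxaspiro[4.5]dec-7-en-4-one
Product: 8 (S)-1-hydroxycyclohex-3-ene-1-carboxylic acid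
Conditions: LiOH, THF/H2O, rt; then aq. HCl to pH 2, extraction
Reagents that add atoms: lithium hydroxide, [Li+].[OH-]
Why: Saponification of the dioxolanone ester gives a hemiacetal alkoxide that collapses with loss of pivalaldehyde, and since no bond to the quaternary carbon is broken C1 keeps its configuration.

Step 5
Reactants: 8 (S)-1-hydroxycyclohex-3-ene-1-carboxylic acid
Product: 9 (1S,4R,5R)-4-bromo-1-hydroxy-6-oxabicyclo[3.2.1]octan-7-one
Conditions: NBS, NaHCO3 (buffer), THF/H2O, 0 °C, dark
Reagents that add atoms: N-bromosuccinimide, O=C1CCC(=O)N1Br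
Why: NBS transfers Br+ reversibly to the C4=C5 alkene; only the bromonium ion on the ring face syn to the C1 hydroxyl (anti to the carboxylate) is productive, and the carboxylate opens it at C5 from the opposite face, which is the well-known halolactonization of cyclohex-3-ene-1-carboxylic acids. The one ring closed is the γ-lactone, formed in the 5-exo mode through a boat-like ring to give the 6-oxabicyclo[3.2.1]octan-7-one and not the 6-endo δ-lactone (2-oxabicyclo[2.2.2]octanone). C5 is set by the tether, because the carboxyl on C1 can reach C5 only on its own ring face, so O5 ends cis to the carboxyl carbon; C4 is set by the anti opening, so bromine ends trans to O5 (trans-diaxial). Both new centres are thus dictated by the existing (S)-C1 centre and no external chiral reagent is needed, whereas the enantiomeric acid would give the mirror-image lactone, which is why the acid must be enantiopure. The step needs γ- over δ-closure, secured by the 5-exo preference, and carboxylate over tertiary hydroxyl attack (which would give a 7-oxabicyclo[2.2.1]heptane), secured by working on the bicarbonate-buffered carboxylate at 0 °C in the dark, conditions that also hold back oxidative decarboxylation of the α-hydroxy acid.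

Step 6
Reactants: 9 (1S,4R,5R)-4-bromo-1-hydroxy-6-oxabicyclo[3.2.1]octan-7-one
Product: 10 (1S,4R,5R)-4-bromo-1-(triethylsilyloxy)-6-oxabicyclo[3.2.1]octan-7-one
Conditions: TESOTf, 2,6-lutidine, CH2Cl2, −40 to 0 °C
Reagents that add atoms: triethylsilyl trifluoromethanesulfonate, CC[Si](CC)(CC)OS(=O)(=O)C(F)(F)F
Why: Silylation of a tertiary alcohol with a silyl triflate and a hindered pyridine base is standard, and the ether blocks O1 against the later acylations and is lost in the final acid step.

Step 7
Reactants: 10 (1S,4R,5R)-4-bromo-1-(triethylsilyloxy)-6-oxabicyclo[3.2.1]octan-7-one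
Product: 11 (1S,5R)-1-(triethylsilyloxy)-6-oxabicyclo[3.2.1]oct-3-en-7-one
Conditions: DBU, toluene, 100 °C
Reagents that add atoms: none
Why: E2 dehydrobromination with an amidine base, in which the axial C4–Br is antiperiplanar only to the axial C3–H (C5–H is equatorial), so the C3=C4 alkene forms and no enol ether.

Step 8
Reactants: 11 (1S,5R)-1-(triethylsilyloxy)-6-oxabicyclo[3.2.1]oct-3-en-7-one
Product: 12 (1S,3R,4R,5R)-3,4-dihydroxy-1-(triethylsilyloxy)-6-oxabicyclo[3.2.1]octan-7-one
Conditions: OsO4 (cat.), N-methylmorpholine N-oxide, acetone/H2O, rt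
Reagents that add atoms: osmium tetroxide, O=[Os](=O)(=O)=O; N-methylmorpholine N-oxide, C[N+]1([O-])CCOCC1; water, O
Why: OsO4-catalysed syn-dihydroxylation takes place on the convex face anti to the lactone bridge and to the allylic C5–O bond, which places O3 and O4 cis to each other and trans to O5.

Step 9
Reactants: 13 caffeic acid
Product: 14 (E)-3-(3,4-diacetoxyphenyl)prop-2-enoic acid
Conditions: Ac2O, pyridine, 4-(dimethylamino)pyridine (cat.), rt; then H2O
Reagents that add atoms: acetic anhydride, CC(=O)OC(C)=O
Why: Pyridine-mediated O-acetylation of both phenols, the aqueous work-up hydrolysing any mixed anhydride at the carboxyl group.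

Step 10
Reactants: 12 (1S,3R,4R,5R)-3,4-dihydroxy-1-(triethylsilyloxy)-6-oxabicyclo[3.2.1]octan-7-one; 14 (E)-3-(3,4-diacetoxyphenyl)prop-2-enoic acid
Product: 16 3-O-[(E)-3,4-diacetoxycinnamoyl]-1-O-triethylsilylquinide (O3 ester of 12, O4–H free), via diacetylcaffeoyl chloride 15 (not isolated)
Conditions: 14, (COCl)2, N,N-dimethylformamide (cat.), CH2Cl2, 0 °C to rt, evaporation; then 12, about one equivalent of the acid chloride, pyridine, CH2Cl2, −20 to 0 °C, dark
Reagents that add atoms: none
Why: Acid chloride formation followed by pyridine-mediated esterification at low temperature with one equivalent should favour the equatorial, unhindered O3–H over the axial O4–H that is flanked by the lactone oxygen.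

Step 11
Reactants: 17 p-coumaric acid
Product: 18 (E)-3-(4-acetoxyphenyl)prop-2-enoic acid
Conditions: Ac2O, pyridine, 4-(dimethylamino)pyridine (cat.), rt; then H2O
Reagents that add atoms: acetic anhydride, CC(=O)OC(C)=O
Why: Pyridine-mediated O-acetylation of the phenol, as in step 9.

Step 12
Reactants: 16 3-O-[(E)-3,4-diacetoxycinnamoyl]-1-O-triethylsilylquinide; 18 (E)-3-(4-acetoxyphenyl)prop-2-enoic acid
Product: 20 4-O-[(E)-4-acetoxycinnamoyl]-3-O-[(E)-3,4-diacetoxycinnamoyl]-1-O-triethylsilylquinide, via 4-acetoxycinnamoyl chloride 19 (not isolated)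
Conditions: 18, (COCl)2, N,N-dimethylformamide (cat.), CH2Cl2, 0 °C to rt, evaporation; then 16, excess acid chloride, pyridine, 4-(dimethylamino)pyridine (cat.), CH2Cl2, rt, dark
Reagents that add atoms: none
Why: Acylation of the remaining axial O4–H with excess acid chloride under nucleophilic catalysis, where O1 is silylated and the first ester already sits at the more stable equatorial site, which disfavours acyl migration.

Step 13
Reactants: 20 4-O-[(E)-4-acetoxycinnamoyl]-3-O-[(E)-3,4-diacetoxycinnamoyl]-1-O-triethylsilylquinide
Product: 21 (1R,3R,4S,5R)-3-{[(E)-3-(3,4-dihydroxyphenyl)prop-2-enoyl]oxy}-1,5-dihydroxy-4-{[(E)-3-(4-hydroxyphenyl)prop-2-enoyl]oxy}cyclohexane-1-carboxylic acid (target)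
Conditions: 2 M aq. HCl/THF, rt to 35 °C, dark; reversed-phase chromatography
Reagents that add atoms: water, O
Why: Acid-catalysed hydrolysis should cleave the three aryl acetates (activated phenyl esters), the silyl ether and the strained bridged lactone (acyl–oxygen cleavage, C5 retained) faster than the two cinnamates of secondary alcohols, and the acidic medium suppresses acyl migration.

Compound list
1 | (R)-lactic acid | C[C@@H](O)C(=O)O | starting material
2 | pivalaldehyde (2,2-dimethylpropanal) | CC(C)(C)C=O | starting material
3 | (2R,5R)-2-tert-butyl-5-methyl-1,3-dioxolan-4-one (tert-butyl and methyl cis) | C[C@H]1O[C@@H](C(C)(C)C)OC1=O | intermediate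
4 | (2S,5S)-5-bromo-2-tert-butyl-5-methyl-1,3-dioxolan-4-one (bromine expected anti to tert-butyl; not isolated) | C[C@@]1(Br)O[C@@H](C(C)(C)C)OC1=O | intermediate
5 | (R)-2-tert-butyl-5-methylidene-1,3-dioxolan-4-one | C=C1O[C@@H](C(C)(C)C)OC1=O | intermediate
6 | buta-1,3-diene | C=CC=C | starting material
7 | (2R,5S)-2-tert-butyl-1,3-dioxaspiro[4.5]dec-7-en-4-one (allylic CH2 of the new ring anti to tert-butyl) | CC(C)(C)[C@H]1OC(=O)[C@@]2(O1)CC=CCC2 | intermediate
8 | (S)-1-hydroxycyclohex-3-ene-1-carboxylic acid | O[C@]1(C(=O)O)CC=CCC1 | intermediate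
9 | (1S,4R,5R)-4-bromo-1-hydroxy-6-oxabicyclo[3.2.1]octan-7-one (Br trans to the lactone oxygen) | Br[C@H]1[C@H](OC2=O)C[C@@]2(O)CC1 | intermediate
10 | (1S,4R,5R)-4-bromo-1-(triethylsilyloxy)-6-oxabicyclo[3.2.1]octan-7-one | Br[C@H]1[C@H](OC2=O)C[C@@]2(O[Si](CC)(CC)CC)CC1 | intermediate
11 | (1S,5R)-1-(triethylsilyloxy)-6-oxabicyclo[3.2.1]oct-3-en-7-one | C1=C[C@H](OC2=O)C[C@@]2(O[Si](CC)(CC)CC)C1 | intermediate
12 | (1S,3R,4R,5R)-3,4-dihydroxy-1-(triethylsilyloxy)-6-oxabicyclo[3.2.1]octan-7-one (1-O-triethylsilylquinide; O3 and O4 cis, both anti to the lactone bridge) | O[C@H]1[C@H](OC2=O)C[C@@]2(O[Si](CC)(CC)CC)C[C@H]1O | intermediate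
13 | caffeic acid | OC(=O)/C=C/c1ccc(O)c(O)c1 | starting material
14 | (E)-3-(3,4-diacetoxyphenyl)prop-2-enoic acid | CC(=O)Oc1ccc(/C=C/C(=O)O)cc1OC(C)=O | intermediate
15 | (E)-3-(3,4-diacetoxyphenyl)prop-2-enoyl chloride (not isolated) | CC(=O)Oc1ccc(/C=C/C(=O)Cl)cc1OC(C)=O | intermediate
16 | 3-O-[(E)-3,4-diacetoxycinnamoyl]-1-O-triethylsilylquinide (ester at the equatorial O3 of 12, ring configuration of 12 retained) | O[C@H]1[C@H](OC2=O)C[C@@]2(O[Si](CC)(CC)CC)C[C@H]1OC(=O)/C=C/c1ccc(OC(C)=O)c(OC(C)=O)c1 | intermediate
17 | p-coumaric acid | OC(=O)/C=C/c1ccc(O)cc1 | starting material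
18 | (E)-3-(4-acetoxyphenyl)prop-2-enoic acid | CC(=O)Oc1ccc(/C=C/C(=O)O)cc1 | intermediate
19 | (E)-3-(4-acetoxyphenyl)prop-2-enoyl chloride (not isolated) | CC(=O)Oc1ccc(/C=C/C(=O)Cl)cc1 | intermediate
20 | 4-O-[(E)-4-acetoxycinnamoyl]-3-O-[(E)-3,4-diacetoxycinnamoyl]-1-O-triethylsilylquinide (ring configuration of 12 retained) | O=C(/C=C/c1ccc(OC(C)=O)cc1)O[C@H]1[C@H](OC2=O)C[C@@]2(O[Si](CC)(CC)CC)C[C@H]1OC(=O)/C=C/c1ccc(OC(C)=O)c(OC(C)=O)c1 | intermediate
21 | (1R,3R,4S,5R)-3-O-(E)-caffeoyl-4-O-(E)-p-coumaroylquinic acid | O=C(/C=C/c1ccc(O)cc1)O[C@H]1[C@H](O)C[C@](O)(C(=O)O)C[C@H]1OC(=O)/C=C/c1ccc(O)c(O)c1 | target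

Total step count: 13
Longest linear sequence: 11 steps (steps 1–8, 10, 12 and 13, from (R)-lactic acid)

Steps most likely to fail

Step 3. The dienophile may polymerise, or add with incomplete facial discrimination, at the temperature that butadiene requires, so that too little diastereomerically pure adduct is obtained. The fallback sets out from buta-1,3-diene 6 and commercial methyl 2-acetoxyacrylate (COC(=O)C(=C)OC(C)=O). Their thermal Diels–Alder reaction (sealed tube, hydroquinone as inhibitor) should give racemic methyl 1-acetoxycyclohex-3-ene-1-carboxylate F1. Preparative chromatography on a chiral stationary phase then separates methyl (S)-1-acetoxycyclohex-3-ene-1-carboxylate F2, the enantiomer being assigned by correlation of a sample with natural quinide after steps 5–8. LiOH in aqueous THF followed by acidification cleaves both ester groups and returns to the route at acid 8; steps 1, 2 and 4 then fall away and step 5 is unchanged.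

Step 10. Discrimination between O3–H and O4–H may be insufficient, leading to the O4 ester or to double acylation. The fallback sets out from diol 12, which is heated with Bu2SnO in toluene with removal of water to give the 3,4-O-dibutylstannylene acetal of 12 F3. Stannylene acetals of cis-diols on six-membered rings are acylated at the equatorial oxygen, so treatment with acid chloride 15 at 0 °C and aqueous work-up should deliver the O3 ester and come back to the route at 16.

Step 13. The slow acid hydrolysis of the aryl acetates demands long exposure, during which the cinnamate esters may hydrolyse or migrate to O5 once the lactone has opened. The fallback sets out from 20 and separates the two tasks. Hydrazinolysis with N2H4·AcOH in N,N-dimethylformamide at 0 °C removes the three aryl acetates selectively and gives 3-O-(E)-caffeoyl-4-O-(E)-p-coumaroyl-1-O-triethylsilylquinide F4. A short treatment with aqueous trifluoroacetic acid in THF then removes the silyl ether and opens the lactone, coming back to the route at target 21.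

Further compounds
F1 | step 3 | methyl 1-acetoxycyclohex-3-ene-1-carboxylate (racemate) | COC(=O)C1(OC(C)=O)CC=CCC1
F2 | step 3 | methyl (S)-1-acetoxycyclohex-3-ene-1-carboxylate | COC(=O)[C@@]1(OC(C)=O)CC=CCC1
F3 | step 10 | 3,4-O-dibutylstannylene acetal of 12 | CCCC[Sn]1(CCCC)O[C@H]2[C@H](OC3=O)C[C@@]3(O[Si](CC)(CC)CC)C[C@H]2O1
F4 | step 13 | 3-O-(E)-caffeoyl-4-O-(E)-p-coumaroyl-1-O-triethylsilylquinide | O=C(/C=C/c1ccc(O)cc1)O[C@H]1[C@H](OC2=O)C[C@@]2(O[Si](CC)(CC)CC)C[C@H]1OC(=O)/C=C/c1ccc(O)c(O)c1
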